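## Retrosynthetic overview

1. The tertiary alcohol is unmasked last from a TEMPO ether by N–O cleavage; the whole tricycle is assembled in the step before.
2. Key step read backwards: ring C opens at the bond between the gem-dimethyl carbon and the carbon bearing the oxygenated isopropyl group, and ring B opens at the bond between the cyclopentane bridgehead and the ring-fusion CH (both are 5-exo radical closures onto prenyl groups). The isobutyryl-bearing carbon is then taken out of ring A with its acyl group as a diazo ketone, which leaves a five-membered cyclopentane-1,2,4-trione.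
3. Enabling feature: in that five-membered ring the two adjacent carbonyl carbons (the later enol carbon and the later ring ketone beside the acyl-bearing carbon) are flanked by two fully substituted carbons, the methyl/prenyl carbon and the prenyl/TEMPO-oxy carbon. The 1,2-diketone therefore cannot enolise and accepts one carbon between its carbonyls; the TEMPO-oxy carbon lies between two carbonyls, so its C–ON bond is a latent radical that can cyclise productively only once ring A has six members.
4. Order of ring formation: five-membered trione ring (bought as 2-methylcyclopentane-1,3-dione; its quaternary stereocentre is set by a desymmetrising transfer hydrogenation), then ring A by one-carbon ring expansion, then ring B, then ring C, the last three in one flask.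

Key step: step 8

Remark: ring A is the six-membered enol-triketone ring, ring B the five-membered ring holding the bridging ketone, ring C the gem-dimethylcyclopentane. The target is treated as the enol tautomer drawn in its SMILES, and descriptors refer to the tautomers drawn.

## Route

Step 1
Reactants: 1 2-methylcyclopentane-1,3-dione; 2 1-bromo-3-methylbut-2-ene (prenyl bromide)
Product: 3 2-methyl-2-(3-methylbut-2-en-1-yl)cyclopentane-1,3-dione
Conditions: NaOH (1.0 equiv, 1 M aq.), Bu4NI (cat.), rt
Reagents that add atoms: prenyl bromide (2), CC(C)=CCBr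
Why: C-alkylation of the symmetrical 2-methyl-1,3-dione enolate by a soft allylic halide in water should build the quaternary carbon; the product is achiral, so no stereocentre is set yet.

Step 2
Reactants: 3 2-methyl-2-(3-methylbut-2-en-1-yl)cyclopentane-1,3-dione
Product: 4 (2R,3R)-3-hydroxy-2-methyl-2-(3-methylbut-2-en-1-yl)cyclopentan-1-one
Conditions: RuCl(p-cymene)[(R,R)-TsDPEN] (1 mol %), HCO2H/Et3N (5:2), CH2Cl2, 30 °C
Reagents that add atoms: none
Why: Noyori asymmetric transfer hydrogenation should desymmetrise the two enantiotopic carbonyls, the chiral ruthenium hydride selecting one of them and delivering hydride from the methyl face (anti to prenyl), which fixes the quaternary carbon as R and the carbinol as R (if the (R,R) complex selects the other carbonyl, its antipode is used).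

Step 3
Reactants: 4 (2R,3R)-3-hydroxy-2-methyl-2-(3-methylbut-2-en-1-yl)cyclopentan-1-one
Product: 5 (2R,3R)-3,5-dihydroxy-2-methyl-2-(3-methylbut-2-en-1-yl)cyclopentan-1-one (both epimers at C5)
Conditions: LDA (2.2 equiv), THF, −78 °C; 2-(phenylsulfonyl)-3-phenyloxaziridine, −78 °C; aq. NH4Cl
Reagents that add atoms: 2-(phenylsulfonyl)-3-phenyloxaziridine, O=S(=O)(c1ccccc1)N1OC1c1ccccc1
Why: The alkoxide–enolate dianion can form only on the CH2 side of the ketone (the other α-carbon is quaternary) and should be hydroxylated there by the oxaziridine (enolate α-hydroxylation); the new carbinol centre forms as a mixture and is erased in step 4.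

Step 4
Reactants: 5 (2R,3R)-3,5-dihydroxy-2-methyl-2-(3-methylbut-2-en-1-yl)cyclopentan-1-one
Product: 6 (5R)-2-hydroxy-5-methyl-5-(3-methylbut-2-en-1-yl)cyclopent-2-ene-1,4-dione (enol form of the 3,3-disubstituted cyclopentane-1,2,4-trione)
Conditions: Dess–Martin periodinane (2.5 equiv), CH2Cl2, 0 °C to rt
Reagents that add atoms: none
Why: Dess–Martin oxidation should take both secondary alcohols to ketones, the α-hydroxy ketone becoming the 1,2-diketone, so that the two sides of the quaternary carbon stay different and its configuration is kept; the product rests as the stable enol.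

Step 5
Reactants: 6 (5R)-2-hydroxy-5-methyl-5-(3-methylbut-2-en-1-yl)cyclopent-2-ene-1,4-dione; 2 1-bromo-3-methylbut-2-ene
Product: 7 (5R)-2-hydroxy-5-methyl-3,5-bis(3-methylbut-2-en-1-yl)cyclopent-2-ene-1,4-dione
Conditions: KOH (1.0 equiv), H2O, 0 °C; 2 (1.0 equiv), 0 °C to rt
Reagents that add atoms: prenyl bromide (2), CC(C)=CCBr
Why: The delocalised anion of the cyclic 2-hydroxy-enedione (a vinylogous acid) should be C-allylated at its central carbon in water, as in the prenylation of cyclic 1,3-diones; the alkylated carbon re-enolises, so no stereocentre results.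

Step 6
Reactants: 7 (5R)-2-hydroxy-5-methyl-3,5-bis(3-methylbut-2-en-1-yl)cyclopent-2-ene-1,4-dione; 8 TEMPO
Product: 9 (5R)-5-methyl-3,5-bis(3-methylbut-2-en-1-yl)-3-[(2,2,6,6-tetramethylpiperidin-1-yl)oxy]cyclopentane-1,2,4-trione (both epimers at C3)
Conditions: PhI(OAc)2 (0.6 equiv), THF, −78 to 0 °C
Reagents that add atoms: TEMPO (8), CC1(C)CCCC(C)(C)N1[O]
Why: Oxidative α-aminoxylation of a 1,3-dicarbonyl: one-electron oxidation of the enol gives the carbon radical between two carbonyls, which TEMPO should cap at carbon because closure onto a prenyl group would here require a 7-oxonorbornane-2,3-dione; either epimer at the new carbon serves, since that centre becomes planar again in step 8.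

Step 7
Reactants: 10 2-methylpropanoyl chloride; 11 (trimethylsilyl)diazomethane
Product: 12 1-diazo-3-methylbutan-2-one
Conditions: 11 (2.0 equiv), MeCN/THF (1:1), 0 °C to rt
Reagents that add atoms: (trimethylsilyl)diazomethane (11), C[Si](C)(C)C=[N+]=[N-]
Why: Acylation of the silyl diazomethane by the acid chloride and loss of chlorotrimethylsilane should give the α-diazo ketone (first stage of an Arndt–Eistert sequence).

Step 8
Reactants: 9 (5R)-5-methyl-3,5-bis(3-methylbut-2-en-1-yl)-3-[(2,2,6,6-tetramethylpiperidin-1-yl)oxy]cyclopentane-1,2,4-trione; 12 1-diazo-3-methylbutan-2-one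
Product: 14 (1S,3S,5S,7S)-8-hydroxy-4,4,7-trimethyl-9-(2-methylpropanoyl)-3-{2-[(2,2,6,6-tetramethylpiperidin-1-yl)oxy]propan-2-yl}tricyclo[5.3.1.0^1,5]undec-8-ene-10,11-dione, via six-membered alkoxyamine 13 (not isolated)
Conditions: Sc(OTf)3 (0.3 equiv), 12 (1.5 equiv), CH2Cl2, −20 to 0 °C; then 2,6-lutidine (0.5 equiv), ClCH2CH2Cl, 70 °C, argon, dark
Reagents that add atoms: 1-diazo-3-methylbutan-2-one (12), CC(C)C(=O)C=[N+]=[N-]
Why: Proposed new method: Sc(OTf)3 chelates the vicinal diketone of 9, the diazo carbon of 12 adds to either of its carbonyls and the neighbouring acyl carbon migrates to the diazonium carbon with loss of N2, so that the five-membered trione ring becomes the six-membered enol-triketone ring A of 13 (closest known type: Buchner–Curtius–Schlotterbeck homologation of non-enolisable cyclic 1,2-diketones to 2-substituted 1,3-diketones); both modes of attack give the same product, and the lone ketone is shielded by its two fully substituted neighbours. Warming then homolyses the C–ON bond at the ring carbon that now lies between two carbonyls of the conjugated triketone, and the persistent radical effect carries the radical through a 5-exo-trig closure onto the prenyl group of the methyl-bearing carbon (ring B, completing the bicyclo[3.2.1]octane) and a 5-exo-trig closure of the new tertiary radical onto the second prenyl group (ring C) before TEMPO caps the last tertiary radical (closest known types: thermal alkoxyamine isomerisation with radical cyclisation, and the same two closures of such enols under Mn(OAc)3/Cu(OAc)2). In the ring-contracted precursor 9 the first closure would have to form a 7-oxonorbornane-2,3-dione, which is why 9 should be a stable carrier of the radical and the cascade is released only by the ring expansion. The methyl-bearing stereocentre from step 2 dictates both bridgeheads, because the CH2–CH bridge can only span the face that carries its CH2, and the ring-fusion CH becomes exo because only the exo radical reaches the second alkene while the endo radical can reopen or be recapped reversibly. The carbon that bears the oxygenated isopropyl group is the one centre without a strong control element (either face of the trisubstituted alkene can be attacked), so its epimer is expected as a companion and is removed by chromatography. The step needs acyl rather than alkyl migration and ring closure before loss of nitroxide by elimination, which the chelated diketone and a homolysis temperature below that at which the tertiary alkoxyamine 14 fragments are meant to secure.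

Step 9
Reactants: 14 (1S,3S,5S,7S)-8-hydroxy-4,4,7-trimethyl-9-(2-methylpropanoyl)-3-{2-[(2,2,6,6-tetramethylpiperidin-1-yl)oxy]propan-2-yl}tricyclo[5.3.1.0^1,5]undec-8-ene-10,11-dione
Product: 15 (1S,3S,5S,7S)-8-hydroxy-3-(2-hydroxypropan-2-yl)-4,4,7-trimethyl-9-(2-methylpropanoyl)tricyclo[5.3.1.0^1,5]undec-8-ene-10,11-dione (CNP0267234.1)
Conditions: Zn dust, AcOH/THF/H2O (3:1:1), 50 °C
Reagents that add atoms: none
Why: Zinc in acetic acid should cleave the N–O bond of the alkoxyamine reductively and leave the tertiary alcohol; no stereocentre is touched and the enolised triketone is inert to these conditions.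

## Compound list

1 | 2-methylcyclopentane-1,3-dione | CC1C(=O)CCC1=O | starting material
2 | 1-bromo-3-methylbut-2-ene (prenyl bromide) | CC(C)=CCBr | starting material
3 | 2-methyl-2-(3-methylbut-2-en-1-yl)cyclopentane-1,3-dione | CC(C)=CCC1(C)C(=O)CCC1=O | intermediate
4 | (2R,3R)-3-hydroxy-2-methyl-2-(3-methylbut-2-en-1-yl)cyclopentan-1-one | O=C1CC[C@@H](O)[C@@]1(C)CC=C(C)C | intermediate
5 | (2R,3R)-3,5-dihydroxy-2-methyl-2-(3-methylbut-2-en-1-yl)cyclopentan-1-one (both epimers at C5) | O=C1C(O)C[C@@H](O)[C@@]1(C)CC=C(C)C | intermediate
6 | (5R)-2-hydroxy-5-methyl-5-(3-methylbut-2-en-1-yl)cyclopent-2-ene-1,4-dione | O=C1C(O)=CC(=O)[C@@]1(C)CC=C(C)C | intermediate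
7 | (5R)-2-hydroxy-5-methyl-3,5-bis(3-methylbut-2-en-1-yl)cyclopent-2-ene-1,4-dione | O=C1C(O)=C(CC=C(C)C)C(=O)[C@@]1(C)CC=C(C)C | intermediate
8 | TEMPO (2,2,6,6-tetramethylpiperidin-1-oxyl) | CC1(C)CCCC(C)(C)N1[O] | starting material
9 | (5R)-5-methyl-3,5-bis(3-methylbut-2-en-1-yl)-3-[(2,2,6,6-tetramethylpiperidin-1-yl)oxy]cyclopentane-1,2,4-trione (both epimers at C3) | O=C1C(=O)C(CC=C(C)C)(ON2C(C)(C)CCCC2(C)C)C(=O)[C@@]1(C)CC=C(C)C | intermediate
10 | 2-methylpropanoyl chloride | CC(C)C(Cl)=O | starting material
11 | (trimethylsilyl)diazomethane | C[Si](C)(C)C=[N+]=[N-] | starting material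
12 | 1-diazo-3-methylbutan-2-one | CC(C)C(=O)C=[N+]=[N-] | intermediate
13 | (4S)-3-hydroxy-4-methyl-4,6-bis(3-methylbut-2-en-1-yl)-2-(2-methylpropanoyl)-6-[(2,2,6,6-tetramethylpiperidin-1-yl)oxy]cyclohex-2-ene-1,5-dione (both epimers at C6; not isolated) | CC(C)C(=O)C1=C(O)[C@](C)(CC=C(C)C)C(=O)C(CC=C(C)C)(ON2C(C)(C)CCCC2(C)C)C1=O | intermediate
14 | (1S,3S,5S,7S)-8-hydroxy-4,4,7-trimethyl-9-(2-methylpropanoyl)-3-{2-[(2,2,6,6-tetramethylpiperidin-1-yl)oxy]propan-2-yl}tricyclo[5.3.1.0^1,5]undec-8-ene-10,11-dione | CC(C)C(=O)C1=C(O)[C@]2(C)C[C@H]3C(C)(C)[C@@H](C(C)(C)ON4C(C)(C)CCCC4(C)C)C[C@@]3(C1=O)C2=O | intermediate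
15 | (1S,3S,5S,7S)-8-hydroxy-3-(2-hydroxypropan-2-yl)-4,4,7-trimethyl-9-(2-methylpropanoyl)tricyclo[5.3.1.0^1,5]undec-8-ene-10,11-dione (CNP0267234.1) | CC(C)C(=O)C1=C(O)[C@]2(C)C[C@H]3C(C)(C)[C@@H](C(C)(C)O)C[C@@]3(C1=O)C2=O | target

## Step count and risks

Total step count: 9. Longest linear sequence: 8 steps (steps 1 to 6, 8 and 9); step 7 is a one-step side branch.

Steps most likely to fail:

**Step 8.** The two stages may not mesh. The weakly nucleophilic diazo ketone may be slow on the hindered diketone, so that acid-induced closure of a prenyl group competes. During the thermal stage the tertiary radicals may lose a β-hydrogen to the nitroxide (alkene plus hydroxylamine) before ring C has closed. The fallback separates the two events and replaces the redox-neutral relay by the known oxidative cyclisation of enolised 1,3-dicarbonyls. From 9 only the cold first stage is run (Sc(OTf)3 or BF3·OEt2, 12, −40 to 0 °C) and 13 is isolated. SmI2 in THF/MeOH at −78 °C removes the aminoxyl group from the carbon between the two carbonyls (reductive cleavage of an α-oxygenated ketone) to give (6S)-3,5-dihydroxy-6-methyl-2,6-bis(3-methylbut-2-en-1-yl)-4-(2-methylpropanoyl)cyclohexa-2,4-dien-1-one F1. Mn(OAc)3·2H2O and Cu(OAc)2·H2O in acetic acid at room temperature should then effect the same two 5-exo closures oxidatively and end in the isopropenyl compound (1S,3R,5S,7S)-8-hydroxy-4,4,7-trimethyl-9-(2-methylpropanoyl)-3-(prop-1-en-2-yl)tricyclo[5.3.1.0^1,5]undec-8-ene-10,11-dione F2, whose epimer at the isopropenyl carbon is removed. Mukaiyama hydration (Co(acac)2, PhSiH3, O2, THF/i-PrOH) adds water to the isopropenyl group in the Markovnikov sense, and the fallback rejoins the route at 15.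

**Step 5.** O-alkylation of the ambident anion and a second alkylation at the same carbon may occur, because the product is as acidic as the starting enol. The fallback replaces the SN2 alkylation by a Tsuji–Trost reaction under neutral conditions: 6, 2-methylbut-3-en-2-ol and Pd(PPh3)4 in toluene at 60 °C. The acidic enol itself ionises the allylic alcohol, the soft enolate attacks the π-prenyl palladium complex at its unsubstituted terminus and at carbon, and water is the only by-product. This goes from 6 directly to 7 and makes no compound outside the list (F0).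

**Step 3.** Retro-aldol ring opening of the lithium β-alkoxide next to the quaternary carbon may occur while the dianion is formed, and the enolate may add to the sulfonimine by-product. In the fallback the hydroxyl of 4 is first silylated (TBSCl, imidazole, DMF) to (2R,3R)-3-[(tert-butyldimethylsilyl)oxy]-2-methyl-2-(3-methylbut-2-en-1-yl)cyclopentan-1-one F3. Its potassium enolate (KHMDS, THF, −78 °C) is hydroxylated with (camphorsulfonyl)oxaziridine to (2R,3R)-3-[(tert-butyldimethylsilyl)oxy]-5-hydroxy-2-methyl-2-(3-methylbut-2-en-1-yl)cyclopentan-1-one F4 (both epimers at C5). HF·pyridine in MeCN removes the silyl group and the fallback rejoins the route at 5.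

## Further compounds

F1 | step 8 | (6S)-3,5-dihydroxy-6-methyl-2,6-bis(3-methylbut-2-en-1-yl)-4-(2-methylpropanoyl)cyclohexa-2,4-dien-1-one | CC(C)C(=O)C1=C(O)[C@](C)(CC=C(C)C)C(=O)C(CC=C(C)C)=C1O
F2 | step 8 | (1S,3R,5S,7S)-8-hydroxy-4,4,7-trimethyl-9-(2-methylpropanoyl)-3-(prop-1-en-2-yl)tricyclo[5.3.1.0^1,5]undec-8-ene-10,11-dione | CC(C)C(=O)C1=C(O)[C@]2(C)C[C@H]3C(C)(C)[C@@H](C(C)=C)C[C@@]3(C1=O)C2=O
F0 | step 5 | none | none
F3 | step 3 | (2R,3R)-3-[(tert-butyldimethylsilyl)oxy]-2-methyl-2-(3-methylbut-2-en-1-yl)cyclopentan-1-one | O=C1CC[C@@H](O[Si](C)(C)C(C)(C)C)[C@@]1(C)CC=C(C)C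
F4 | step 3 | (2R,3R)-3-[(tert-butyldimethylsilyl)oxy]-5-hydroxy-2-methyl-2-(3-methylbut-2-en-1-yl)cyclopentan-1-one (both epimers at C5) | O=C1C(O)C[C@@H](O[Si](C)(C)C(C)(C)C)[C@@]1(C)CC=C(C)C
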